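**Retrosynthetic overview**

1. The target 21 comes from bis-MOM isoflavone 20. Ring C is closed last (O1–C2) from α-formyl deoxybenzoin 17, which arises from chalcone 15 (aldehyde 12 + ketone 14) by nucleophilic epoxidation and a 1,2-aroyl shift.
2. Aldehyde 12 comes from methyl 2,4-dihydroxy-5-(1,1-dimethylallyl)benzoate 9, the aromatised form of dione ester 7; the ester carbon of 7 ends as C3 of ring C.
3. Dione ester 7 comes from a Michael–Claisen annulation of methyl acetoacetate 5 with the 2-(1,1-dimethylallyl)acrylate 4, forming C1'–C6' and C3'–C4'. Acrylate 4 comes from methyl 3,3-dimethylpent-4-enoate 1 by α-methylenation.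
4. Feature: ring B (C1'–C6') is a resorcinol with OH on C2' and C4', carbon substituents on C1' and C5', and hydrogen on C3' and C6'. It is the aromatised form of a 4,6-disubstituted cyclohexane-1,3-dione, so C3' is unsubstituted by construction.
5. Ring order: ring B (steps 3 and 4), ring A bought as phloroacetophenone 13, ring C last (step 12).

Key step: step 3

Remark on the chemistry: ester 1 is assumed to be purchasable. The terminal vinyl group rules out Pd/C dehydrogenation (the hydrogen released would saturate it) and trivalent thallium or iodine oxidants (they attack it), so aromatisation uses bromination–dehydrobromination and the 1,2-shift goes through a nucleophilically formed epoxide. Racemic or epimeric intermediates (2, 3, 6, 7, 16, 17) lose their centres before the achiral target.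

**Route**

Step 1
Reactants: 1 methyl 3,3-dimethylpent-4-enoate
Product: 2 methyl 2-[(dimethylamino)methyl]-3,3-dimethylpent-4-enoate (racemic)
Conditions: LiN(i-Pr)2, THF, −78 °C; then [CH2=NMe2]I, −78 °C to rt
Reagents that add atoms: N,N-dimethylmethyleneiminium iodide (Eschenmoser's salt), C=[N+](C)C.[I-]
Why: Mannich aminomethylation of the lithium ester enolate with a preformed iminium salt, which is small and electrophilic enough to reach the α-carbon next to the quaternary centre; the new stereocentre forms as a racemate and is removed in step 2.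

Step 2
Reactants: 2 methyl 2-[(dimethylamino)methyl]-3,3-dimethylpent-4-enoate
Product: 4 methyl 3,3-dimethyl-2-methylidenepent-4-enoate, via trimethylammonium iodide 3 (not isolated)
Conditions: MeI, MeOH, rt; then K2CO3, H2O/CH2Cl2, rt
Reagents that add atoms: none
Why: N-methylation turns the amine into a leaving group and mild base triggers an E1cB (Hofmann-type) β-elimination to the α-methylene ester, whose skipped diene cannot isomerise because the carbon between the two alkenes is quaternary.

Step 3
Reactants: 4 methyl 3,3-dimethyl-2-methylidenepent-4-enoate; 5 methyl acetoacetate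
Product: 7 methyl 5-(2-methylbut-3-en-2-yl)-2,4-dioxocyclohexane-1-carboxylate, via Michael adduct 6 (not isolated)
Conditions: NaOMe, MeOH, reflux; then aq. HCl, 0 °C
Reagents that add atoms: none
Why: Methoxide deprotonates the acetoacetate at its doubly activated carbon, which adds to the unhindered β-methylene of 4 (Michael addition, bond C1'–C6'); after proton transfer the small equilibrium share of the acetyl-methyl enolate of adduct 6 acylates itself on the ester of the former acrylate (Claisen/Dieckmann-type condensation, bond C3'–C4'), and deprotonation of the resulting 1,3-dione (pKa about 5) pulls both equilibria to product. The closest known reaction type is the Michael–Claisen synthesis of 4-alkoxycarbonylcyclohexane-1,3-diones (dihydroresorcylates) from acetoacetates and α,β-unsaturated esters. The ring closes in the 6-exo-trig mode, the attacked ester carbonyl oxygen staying outside the ring. The two new centres (C1 and C5 of the cyclohexane) form without control as an epimerisable, enolising mixture, which is of no consequence because both become sp2 carbons in step 4. Only constitutional selectivity is needed, and the substrate secures it: the sole Michael donor is the carbon between the two carbonyl groups, the sole acceptor position is the CH2 terminus, and the acetyl methyl is the only enolisable carbon that can reach an ester carbonyl through a six-membered transition state (every alternative would close a four-membered ring). The isolated vinyl group is unconjugated, has no allylic hydrogen on the quaternary carbon and should be inert to methoxide.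

Step 4
Reactants: 7 methyl 5-(2-methylbut-3-en-2-yl)-2,4-dioxocyclohexane-1-carboxylate
Product: 9 methyl 2,4-dihydroxy-5-(2-methylbut-3-en-2-yl)benzoate, via bromodione 8 (not isolated)
Conditions: Br2 (1.0 equiv, slow addition), DMF, 0 °C; then 80 °C
Reagents that add atoms: none
Why: Bromination–dehydrobromination aromatisation of a dihydroresorcylate, in which the dione enol is brominated at C3 far faster than bromine adds to a monosubstituted alkene at 0 °C and the bis-enol tautomer then loses HBr (bromide from C3, proton from C6) on warming, with DMF acting as the HBr acceptor.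

Step 5
Reactants: 9 methyl 2,4-dihydroxy-5-(2-methylbut-3-en-2-yl)benzoate
Product: 10 methyl 2,4-bis(methoxymethoxy)-5-(2-methylbut-3-en-2-yl)benzoate
Conditions: NaH, MOMCl, DMF, 0 °C to rt
Reagents that add atoms: chloromethyl methyl ether (MOMCl), COCCl
Why: Williamson-type O-alkylation of both phenoxides (NaH is needed for the hydrogen-bonded 2-OH), giving acetals that withstand hydride, hydroxide and peroxide and keep the ring-B oxygens masked until ring C is closed.

Step 6
Reactants: 10 methyl 2,4-bis(methoxymethoxy)-5-(2-methylbut-3-en-2-yl)benzoate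
Product: 11 [2,4-bis(methoxymethoxy)-5-(2-methylbut-3-en-2-yl)phenyl]methanol
Conditions: LiAlH4, THF, 0 °C
Reagents that add atoms: none
Why: Hydride reduction of the aryl ester to the benzylic alcohol, with the isolated alkene and the MOM acetals inert to LiAlH4.

Step 7
Reactants: 11 [2,4-bis(methoxymethoxy)-5-(2-methylbut-3-en-2-yl)phenyl]methanol
Product: 12 2,4-bis(methoxymethoxy)-5-(2-methylbut-3-en-2-yl)benzaldehyde
Conditions: MnO2, CH2Cl2, rt
Reagents that add atoms: none
Why: Heterogeneous MnO2 oxidation is selective for benzylic alcohols, stops at the aldehyde and does not touch the vinyl group.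

Step 8
Reactants: 13 2,4,6-trihydroxyacetophenone
Product: 14 1-[2,4,6-tris(prop-2-enyloxy)phenyl]ethan-1-one
Conditions: allyl bromide, K2CO3, DMF, 60 °C
Reagents that add atoms: allyl bromide, C=CCBr
Why: Threefold Williamson O-allylation in a dipolar aprotic solvent (which favours O- over C-alkylation of the phloroglucinol nucleus); allyl ethers are chosen because an ortho allyloxy group, unlike an acetal, is not lost after reversible attack on the cation of step 11 and can later be removed without acid or hydrogen.

Step 9
Reactants: 12 2,4-bis(methoxymethoxy)-5-(2-methylbut-3-en-2-yl)benzaldehyde; 14 1-[2,4,6-tris(prop-2-enyloxy)phenyl]ethan-1-one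
Product: 15 (E)-3-[2,4-bis(methoxymethoxy)-5-(2-methylbut-3-en-2-yl)phenyl]-1-[2,4,6-tris(prop-2-enyloxy)phenyl]prop-2-en-1-one
Conditions: KOH, EtOH/H2O, rt
Reagents that add atoms: none
Why: Claisen–Schmidt (crossed aldol) condensation between the only enolisable partner 14 and the non-enolisable aldehyde 12, with E1cB dehydration giving the E-enone under thermodynamic control.

Step 10
Reactants: 15 (E)-3-[2,4-bis(methoxymethoxy)-5-(2-methylbut-3-en-2-yl)phenyl]-1-[2,4,6-tris(prop-2-enyloxy)phenyl]prop-2-en-1-one
Product: 16 trans-{3-[2,4-bis(methoxymethoxy)-5-(2-methylbut-3-en-2-yl)phenyl]oxiran-2-yl}[2,4,6-tris(prop-2-enyloxy)phenyl]methanone (racemic)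
Conditions: 30% H2O2, aq. NaOH, MeOH/THF, 0 °C to rt
Reagents that add atoms: hydrogen peroxide, OO
Why: Weitz–Scheffer nucleophilic epoxidation, in which hydroperoxide anion adds only to the enone β-carbon so that the vinyl and allyl groups are untouched, and closure of the freely rotating enolate gives the trans-epoxide as a racemate whose two centres are lost again in step 11.

Step 11
Reactants: 16 trans-{3-[2,4-bis(methoxymethoxy)-5-(2-methylbut-3-en-2-yl)phenyl]oxiran-2-yl}[2,4,6-tris(prop-2-enyloxy)phenyl]methanone
Product: 17 2-[2,4-bis(methoxymethoxy)-5-(2-methylbut-3-en-2-yl)phenyl]-3-oxo-3-[2,4,6-tris(prop-2-enyloxy)phenyl]propanal (racemic, in equilibrium with its hydroxymethylene enol)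
Conditions: BF3·OEt2 (0.3 equiv), CH2Cl2, −40 to 0 °C
Reagents that add atoms: none
Why: Meinwald-type rearrangement of a chalcone epoxide, in which the Lewis acid opens the epoxide at the benzylic carbon stabilised by the 2,4-dioxygenated ring B and the aroyl group undergoes a 1,2-shift to that carbon, so that ring B stays on the future C3 and the former acetyl carbon becomes the formyl group (future C2); the new centre is racemic and enolisable.

Step 12
Reactants: 17 2-[2,4-bis(methoxymethoxy)-5-(2-methylbut-3-en-2-yl)phenyl]-3-oxo-3-[2,4,6-tris(prop-2-enyloxy)phenyl]propanal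
Product: 20 3-[2,4-bis(methoxymethoxy)-5-(2-methylbut-3-en-2-yl)phenyl]-5,7-dihydroxy-4H-chromen-4-one, via enaminone 18 (not isolated), via triol enaminone 19 (not isolated)
Conditions: pyrrolidine, THF, rt; Pd(PPh3)4 (5 mol %), rt; then AcOH, 50 °C
Reagents that add atoms: none
Why: Condensation of the formyl group with the secondary amine gives an enaminone that masks the acidic 1,3-dicarbonyl against C-allylation, zerovalent palladium then transfers the three allyl groups to pyrrolidine (Tsuji–Trost deallylation of aryl allyl ethers), and under acetic acid the freed ring-A 2-OH closes ring C by 6-endo addition–elimination with loss of pyrrolidine while the still-protected ring-B oxygens cannot compete to form a benzofuran.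

Step 13
Reactants: 20 3-[2,4-bis(methoxymethoxy)-5-(2-methylbut-3-en-2-yl)phenyl]-5,7-dihydroxy-4H-chromen-4-one
Product: 21 3-[2,4-dihydroxy-5-(2-methylbut-3-en-2-yl)phenyl]-5,7-dihydroxy-4H-chromen-4-one
Conditions: 3 M aq. HCl, MeOH, 40 °C
Reagents that add atoms: none
Why: Acid-catalysed acetal exchange with methanol should remove both MOM groups, and the conditions are kept mild so that the 4'-OH does not add to the neighbouring monosubstituted alkene, which would require a secondary carbocation.

**Compound list**

1 | methyl 3,3-dimethylpent-4-enoate | COC(=O)CC(C)(C)C=C | starting material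
2 | methyl 2-[(dimethylamino)methyl]-3,3-dimethylpent-4-enoate (racemic) | COC(=O)C(CN(C)C)C(C)(C)C=C | intermediate
3 | [2-(methoxycarbonyl)-3,3-dimethylpent-4-en-1-yl]trimethylammonium iodide (racemic, not isolated) | COC(=O)C(C[N+](C)(C)C)C(C)(C)C=C.[I-] | intermediate
4 | methyl 3,3-dimethyl-2-methylidenepent-4-enoate | C=CC(C)(C)C(=C)C(=O)OC | intermediate
5 | methyl acetoacetate | COC(=O)CC(C)=O | starting material
6 | dimethyl 2-acetyl-4-(2-methylbut-3-en-2-yl)pentanedioate (diastereomer mixture, not isolated) | COC(=O)C(C(C)=O)CC(C(=O)OC)C(C)(C)C=C | intermediate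
7 | methyl 5-(2-methylbut-3-en-2-yl)-2,4-dioxocyclohexane-1-carboxylate (mixture of epimers and enol tautomers) | COC(=O)C1CC(C(C)(C)C=C)C(=O)CC1=O | intermediate
8 | methyl 3-bromo-5-(2-methylbut-3-en-2-yl)-2,4-dioxocyclohexane-1-carboxylate (stereoisomer and tautomer mixture, not isolated) | COC(=O)C1CC(C(C)(C)C=C)C(=O)C(Br)C1=O | intermediate
9 | methyl 2,4-dihydroxy-5-(2-methylbut-3-en-2-yl)benzoate | COC(=O)c1cc(C(C)(C)C=C)c(O)cc1O | intermediate
10 | methyl 2,4-bis(methoxymethoxy)-5-(2-methylbut-3-en-2-yl)benzoate | COCOc1cc(OCOC)c(C(C)(C)C=C)cc1C(=O)OC | intermediate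
11 | [2,4-bis(methoxymethoxy)-5-(2-methylbut-3-en-2-yl)phenyl]methanol | COCOc1cc(OCOC)c(C(C)(C)C=C)cc1CO | intermediate
12 | 2,4-bis(methoxymethoxy)-5-(2-methylbut-3-en-2-yl)benzaldehyde | COCOc1cc(OCOC)c(C(C)(C)C=C)cc1C=O | intermediate
13 | 2,4,6-trihydroxyacetophenone | CC(=O)c1c(O)cc(O)cc1O | starting material
14 | 1-[2,4,6-tris(prop-2-enyloxy)phenyl]ethan-1-one | CC(=O)c1c(OCC=C)cc(OCC=C)cc1OCC=C | intermediate
15 | (E)-3-[2,4-bis(methoxymethoxy)-5-(2-methylbut-3-en-2-yl)phenyl]-1-[2,4,6-tris(prop-2-enyloxy)phenyl]prop-2-en-1-one | C=CCOc1cc(OCC=C)c(C(=O)/C=C/c2cc(C(C)(C)C=C)c(OCOC)cc2OCOC)c(OCC=C)c1 | intermediate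
16 | trans-{3-[2,4-bis(methoxymethoxy)-5-(2-methylbut-3-en-2-yl)phenyl]oxiran-2-yl}[2,4,6-tris(prop-2-enyloxy)phenyl]methanone (racemic; 2S,3R enantiomer drawn) | C=CCOc1cc(OCC=C)c(C(=O)[C@H]2O[C@@H]2c3cc(C(C)(C)C=C)c(OCOC)cc3OCOC)c(OCC=C)c1 | intermediate
17 | 2-[2,4-bis(methoxymethoxy)-5-(2-methylbut-3-en-2-yl)phenyl]-3-oxo-3-[2,4,6-tris(prop-2-enyloxy)phenyl]propanal (racemic, enolisable) | C=CCOc1cc(OCC=C)c(C(=O)C(C=O)c2cc(C(C)(C)C=C)c(OCOC)cc2OCOC)c(OCC=C)c1 | intermediate
18 | 2-[2,4-bis(methoxymethoxy)-5-(2-methylbut-3-en-2-yl)phenyl]-3-(pyrrolidin-1-yl)-1-[2,4,6-tris(prop-2-enyloxy)phenyl]prop-2-en-1-one (drawn E; geometry of no consequence; not isolated) | C=CCOc1cc(OCC=C)c(C(=O)/C(=C/N2CCCC2)c3cc(C(C)(C)C=C)c(OCOC)cc3OCOC)c(OCC=C)c1 | intermediate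
19 | 2-[2,4-bis(methoxymethoxy)-5-(2-methylbut-3-en-2-yl)phenyl]-3-(pyrrolidin-1-yl)-1-(2,4,6-trihydroxyphenyl)prop-2-en-1-one (drawn E; not isolated) | Oc1cc(O)c(C(=O)/C(=C/N2CCCC2)c3cc(C(C)(C)C=C)c(OCOC)cc3OCOC)c(O)c1 | intermediate
20 | 3-[2,4-bis(methoxymethoxy)-5-(2-methylbut-3-en-2-yl)phenyl]-5,7-dihydroxy-4H-chromen-4-one | C=CC(C)(C)c1cc(-c2coc3cc(O)cc(O)c3c2=O)c(OCOC)cc1OCOC | intermediate
21 | 3-[2,4-dihydroxy-5-(2-methylbut-3-en-2-yl)phenyl]-5,7-dihydroxy-4H-chromen-4-one | C=CC(C)(C)c1cc(-c2coc3cc(O)cc(O)c3c2=O)c(O)cc1O | target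

**Step count**

Total: 13 steps. Longest linear sequence: 12 steps (steps 1–7 and 9–13; step 8 is a one-step side branch).

**Steps most likely to fail**

Step 4. Bromine, either free or regenerated from the bromodione and HBr on heating, may add to the vinyl group or brominate the electron-rich product at C3 instead of leaving as HBr. The fallback avoids electrophilic halogen and acid. It sets out from 7, which is converted with LiN(i-Pr)2 (2.2 equiv) in THF at −78 °C into its dianion and selenenylated with PhSeBr at the ester-bearing carbon to give methyl 5-(2-methylbut-3-en-2-yl)-2,4-dioxo-1-(phenylselanyl)cyclohexane-1-carboxylate F4. Oxidation with H2O2 and pyridine in CH2Cl2 at 0 °C gives the selenoxide methyl 5-(2-methylbut-3-en-2-yl)-2,4-dioxo-1-(phenylseleninyl)cyclohexane-1-carboxylate F5, which undergoes syn-elimination toward C6 and tautomerises. The route is rejoined at 9.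

Step 11. The benzylic cation may be intercepted before the aroyl group migrates: by fluoride, by the ortho allyloxy oxygen with loss of the allyl group, or through Lewis-acid cleavage of the ring-B acetals. The fallback makes 17 by C-formylation of the deoxybenzoin, with no cationic step. It sets out from 11 and from purchased 2,4,6-trihydroxybenzaldehyde, which is allylated (allyl bromide, K2CO3, DMF) to 2,4,6-tris(prop-2-enyloxy)benzaldehyde F6. Alcohol 11 is converted with MsCl, Et3N and LiCl into 1-(chloromethyl)-2,4-bis(methoxymethoxy)-5-(2-methylbut-3-en-2-yl)benzene F7, and zinc dust with LiCl in THF gives [2,4-bis(methoxymethoxy)-5-(2-methylbut-3-en-2-yl)benzyl]zinc chloride F8. This adds to F6 (MgCl2 as promoter) to give 2-[2,4-bis(methoxymethoxy)-5-(2-methylbut-3-en-2-yl)phenyl]-1-[2,4,6-tris(prop-2-enyloxy)phenyl]ethan-1-ol F9. Dess–Martin periodinane oxidises it to 2-[2,4-bis(methoxymethoxy)-5-(2-methylbut-3-en-2-yl)phenyl]-1-[2,4,6-tris(prop-2-enyloxy)phenyl]ethan-1-one F10, and ethyl formate with NaH in THF formylates the benzylic methylene. The route is rejoined at 17.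

Step 3. Closure onto the ester next to the tertiary-alkyl-bearing carbon may be too slow, so that methoxide cleaves the acetyl group of adduct 6 (retro-Claisen) or the Michael addition reverts. The fallback reverses the roles so that the electrophilic ester is an unhindered malonate ester. It sets out from 4, which is saponified (LiOH, THF/H2O) to 3,3-dimethyl-2-methylidenepent-4-enoic acid F1 and treated with MeLi (2.2 equiv, Et2O, 0 °C) to give 4,4-dimethyl-3-methylidenehex-5-en-2-one F2. Dimethyl malonate and NaOMe in refluxing MeOH add to the enone to give dimethyl 2-(2-acetyl-3,3-dimethylpent-4-en-1-yl)propanedioate F3, whose methyl ketone enolate closes onto a malonate ester in the 6-exo-trig mode. The route is rejoined at 7.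

**Further compounds**

F1 | step 3 | 3,3-dimethyl-2-methylidenepent-4-enoic acid | C=CC(C)(C)C(=C)C(=O)O
F2 | step 3 | 4,4-dimethyl-3-methylidenehex-5-en-2-one | CC(=O)C(=C)C(C)(C)C=C
F3 | step 3 | dimethyl 2-(2-acetyl-3,3-dimethylpent-4-en-1-yl)propanedioate (racemic) | COC(=O)C(CC(C(C)=O)C(C)(C)C=C)C(=O)OC
F4 | step 4 | methyl 5-(2-methylbut-3-en-2-yl)-2,4-dioxo-1-(phenylselanyl)cyclohexane-1-carboxylate (diastereomer mixture) | COC(=O)C1([Se]c2ccccc2)CC(C(C)(C)C=C)C(=O)CC1=O
F5 | step 4 | methyl 5-(2-methylbut-3-en-2-yl)-2,4-dioxo-1-(phenylseleninyl)cyclohexane-1-carboxylate (diastereomer mixture) | COC(=O)C1([Se](=O)c2ccccc2)CC(C(C)(C)C=C)C(=O)CC1=O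
F6 | step 11 | 2,4,6-tris(prop-2-enyloxy)benzaldehyde | O=Cc1c(OCC=C)cc(OCC=C)cc1OCC=C
F7 | step 11 | 1-(chloromethyl)-2,4-bis(methoxymethoxy)-5-(2-methylbut-3-en-2-yl)benzene | ClCc1cc(C(C)(C)C=C)c(OCOC)cc1OCOC
F8 | step 11 | [2,4-bis(methoxymethoxy)-5-(2-methylbut-3-en-2-yl)benzyl]zinc chloride | Cl[Zn]Cc1cc(C(C)(C)C=C)c(OCOC)cc1OCOC
F9 | step 11 | 2-[2,4-bis(methoxymethoxy)-5-(2-methylbut-3-en-2-yl)phenyl]-1-[2,4,6-tris(prop-2-enyloxy)phenyl]ethan-1-ol (racemic) | OC(Cc1cc(C(C)(C)C=C)c(OCOC)cc1OCOC)c1c(OCC=C)cc(OCC=C)cc1OCC=C
F10 | step 11 | 2-[2,4-bis(methoxymethoxy)-5-(2-methylbut-3-en-2-yl)phenyl]-1-[2,4,6-tris(prop-2-enyloxy)phenyl]ethan-1-one | O=C(Cc1cc(C(C)(C)C=C)c(OCOC)cc1OCOC)c1c(OCC=C)cc(OCC=C)cc1OCC=C
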